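**Retrosynthetic overview**
1. Ester C–O bond: target 7 ⇒ 2,3-dihydroxybenzoic acid (6) + (S)-18-methylicosan-1-ol (5), joined without protecting groups (Mitsunobu).
2. Key C16–C17 bond: 5 ⇒ 16-hydroxyhexadecanal (2), used as its N–H hydrazone (a carbanion equivalent of the aldehyde carbon), + (S)-1-bromo-2-methylbutane (3). Two normally electrophilic carbons are joined, N2 is lost, and the CH2–CH2 link forms directly.
3. 2 ⇒ 16-hexadecanolide (1) by half-reduction.
4. Rings: none is formed. The benzene ring is bought intact in 6, the macrolactone ring of 1 is only opened, and the single stereocenter is bought in 3.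

Assumption: 16-hexadecanolide, (S)-1-bromo-2-methylbutane and 2,3-dihydroxybenzoic acid are taken as commercial, and the in-flask hydrazone formation plus coupling is counted as one step.

**Step 1**
Reactants: 1 16-hexadecanolide (oxacycloheptadecan-2-one)
Product: 2 16-hydroxyhexadecanal
Conditions: i-Bu2AlH (1.1 equiv), CH2Cl2, −78 °C, 1 h; then aq. potassium sodium tartrate, rt
Reagents that add atoms: none
Why: Partial hydride reduction of an ester: the tetrahedral aluminium hemiacetal of the strain-free macrolactone is stable at −78 °C and collapses only on work-up to the open-chain hydroxy aldehyde, which cannot close to a favourable lactol.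

**Step 2**
Reactants: 2 16-hydroxyhexadecanal; 3 (S)-1-bromo-2-methylbutane (1.5 equiv)
Product: 5 (S)-18-methylicosan-1-ol, via 16-hydroxyhexadecanal hydrazone 4 (not isolated)
Conditions: N2H4·H2O (1.2 equiv), THF, rt, 1 h, dry over Na2SO4; then 3, Ni(cod)2 (10 mol%), 4,4'-di-tert-butyl-2,2'-bipyridine (12 mol%), K3PO4 (2 equiv), THF, 60 °C, 16 h
Reagents that add atoms: hydrazine monohydrate, NN.O (its two nitrogens sit in intermediate 4 and leave as N2; none remain in 5)
Why: Proposed new method: the N–H hydrazone 4 is a carbanion equivalent of the aldehyde carbon of 2 – base-assisted N–H deprotonation on nickel gives an N-bound diazenyl (aza-allyl) anion that is nucleophilic at carbon, zerovalent nickel activates the primary C–Br bond of 3 by halogen abstraction and radical capture, C(sp3)–C(sp3) reductive elimination gives a monoalkyl diazene that loses N2 in Wolff–Kishner fashion to leave the C16–C17 CH2–CH2 bond, so two carbons that are both electrophilic in 2 and 3 are joined with no residual functional group; the stereocenter of 3 is β to the reacting carbon, no bond to it is made or broken and the bipyridine ligand disfavours β-hydride chain walking, so the (S) configuration is carried over unchanged; closest known reaction type: nickel-catalysed denitrogenative cross-coupling of aldehyde hydrazones (mostly of aryl aldehydes) with unactivated alkyl halides and the related ruthenium-catalysed hydrazone additions, extended here to a fully aliphatic hydrazone with a free hydroxyl.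

**Step 3**
Reactants: 5 (S)-18-methylicosan-1-ol; 6 2,3-dihydroxybenzoic acid (1.5 equiv)
Product: 7 gentiside H, (S)-18-methylicosyl 2,3-dihydroxybenzoate
Conditions: PPh3 (1.3 equiv), DIAD (1.3 equiv, added last), THF, 0 °C to rt
Reagents that add atoms: none
Why: Mitsunobu esterification: the carboxylic acid (pKa about 3) is far more acidic than the phenols (pKa about 10), so the carboxylate alone displaces the primary alkoxyphosphonium, as in Mitsunobu esterifications and lactonisations of unprotected hydroxybenzoic acids; no stereocenter is involved.

**Compound list**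
1 | 16-hexadecanolide (oxacycloheptadecan-2-one) | O=C1CCCCCCCCCCCCCCCO1 | starting material
2 | 16-hydroxyhexadecanal | O=CCCCCCCCCCCCCCCCO | intermediate
3 | (S)-1-bromo-2-methylbutane | CC[C@H](C)CBr | starting material
4 | 16-hydroxyhexadecanal hydrazone, (E)-16-hydrazinylidenehexadecan-1-ol | N/N=C/CCCCCCCCCCCCCCCO | intermediate
5 | (S)-18-methylicosan-1-ol | CC[C@H](C)CCCCCCCCCCCCCCCCCO | intermediate
6 | 2,3-dihydroxybenzoic acid | OC(=O)c1cccc(O)c1O | starting material
7 | gentiside H, (S)-18-methylicosyl 2,3-dihydroxybenzoate | CC[C@H](C)CCCCCCCCCCCCCCCCCOC(=O)c1cccc(O)c1O | target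

**Step count and risks**
Total steps: 3. Longest linear sequence: 3 (1 → 2 → 5 → 7).

Steps most likely to fail, in order of risk:

Step 2 (key coupling). An aliphatic N–H hydrazone may form the azine, be N-alkylated, or simply be reduced to hexadecan-1-ol. The fallback sets out from 2 and uses the classical masked acyl anion. Aldehyde 2 is converted with propane-1,3-dithiol and BF3·OEt2 in CH2Cl2 into 2-(15-hydroxypentadecyl)-1,3-dithiane F2. Its O,C-dianion (n-BuLi, 2.2 equiv, THF/DMPU, −30 °C) is alkylated with 3 to give 2-(15-hydroxypentadecyl)-2-[(S)-2-methylbutyl]-1,3-dithiane F3. Desulfurisation with Raney Ni in refluxing EtOH returns to the route at 5.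

Step 3 (esterification). The free catechol may tie up PPh3/DIAD as a cyclic phosphorane or be O-alkylated. The fallback sets out from 5 and activates the acyl partner instead, with the phenols masked. Alcohol 5 is coupled (EDC·HCl, DMAP, CH2Cl2) with purchased 2,3-bis(benzyloxy)benzoic acid F4 to give (S)-18-methylicosyl 2,3-bis(benzyloxy)benzoate F5. Hydrogenolysis (H2, Pd/C, EtOAc) returns to the route at 7.

Step 1 (half-reduction). Over-reduction to hexadecane-1,16-diol is possible. The fallback sets out from 1. The lactone is opened with MeNH(OMe)·HCl and i-PrMgCl in THF to the Weinreb amide 16-hydroxy-N-methoxy-N-methylhexadecanamide F1. Its chelated LiAlH4 adduct (THF, 0 °C) stops at the aldehyde stage and returns to the route at 2.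

**Further compounds**
F1 | step 1 | 16-hydroxy-N-methoxy-N-methylhexadecanamide | CON(C)C(=O)CCCCCCCCCCCCCCCO
F2 | step 2 | 2-(15-hydroxypentadecyl)-1,3-dithiane | OCCCCCCCCCCCCCCCC1SCCCS1
F3 | step 2 | 2-(15-hydroxypentadecyl)-2-[(S)-2-methylbutyl]-1,3-dithiane | CC[C@H](C)CC1(CCCCCCCCCCCCCCCO)SCCCS1
F4 | step 3 | 2,3-bis(benzyloxy)benzoic acid | OC(=O)c1cccc(OCc2ccccc2)c1OCc1ccccc1
F5 | step 3 | (S)-18-methylicosyl 2,3-bis(benzyloxy)benzoate | CC[C@H](C)CCCCCCCCCCCCCCCCCOC(=O)c1cccc(OCc2ccccc2)c1OCc1ccccc1
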